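## Retrosynthetic overview

1. Numbering (daucane): C1 = quaternary ring-fusion carbon (CH3), C2/C3 = CH2, C4 = isopropyl carbinol, C5 = ring-fusion CH, C6 = ester-bearing CH, C7 = CH2, C8 = methyl carbinol, C9=C10 alkene; β = face of the C1 methyl group; "14-nor" = C8 methyl still missing.
2. Endgame: ester ⇒ triol (only the C6 OH is secondary); C8–OH and C9=C10 ⇒ 6α-OH-directed epoxidation of a 7,9-dien-6α-ol and hydride opening at C7; the 8-methyl dienone ⇒ the plain C6 ketone by dehydrogenation and methyl cuprate addition.
3. Key disconnection: the cyclopentane is cut at C2–C3 and C4–C5, a formal [3+2] of the three-carbon unit C2–C1–C5 with the two alkyne carbons of 3-methylbut-1-yne, run as a SmI2-catalysed radical relay on a bicyclic cyclopropyl ketone; C4–OH then follows by convex-face hydration and C5 by epimerisation.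
4. Enabling feature: the quaternary C1 carries C2 and is bonded to C5, and C5 is α to the oxygenated C6; at the C6 ketone level, C1/C2/C5 can be a temporary cyclopropane fused to the seven-membered ring and conjugated with C6=O, and this ring fusion directs cleavage to the exocyclic C2–C5 bond.
5. Ring order: seven-membered ring (bought) → temporary cyclopropane → five-membered ring (key step); one catalyst-set carbinol relays to C1, then C5, C4, C6 and C8 by substrate control.

Key step: step 4

Remark: 3-methylcyclohept-2-en-1-one (compound 1) is taken as a catalogue compound; if it had to be made, two steps from cyclohept-2-en-1-one (MeLi addition, then oxidative transposition) would precede step 1.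

## Route

Step 1
Reactants: 1 3-methylcyclohept-2-en-1-one
Product: 2 (S)-3-methylcyclohept-2-en-1-ol
Conditions: (R)-1-methyl-3,3-diphenyltetrahydro-1H,3H-pyrrolo[1,2-c][1,3,2]oxazaborole (10 mol%), BH3·SMe2, THF, −20 °C; MeOH quench
Reagents that add atoms: none
Why: Corey–Bakshi–Shibata reduction: with the alkenyl branch as the large group, the (R)-oxazaborolidine–borane complex should deliver hydride to the carbonyl face that gives the (S)-allylic alcohol, the only stereocenter of the route that is set by a chiral catalyst.

Step 2
Reactants: 2 (S)-3-methylcyclohept-2-en-1-ol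
Product: 3 (1R,2S,7S)-7-methylbicyclo[5.1.0]octan-2-ol
Conditions: Et2Zn, CH2I2, CH2Cl2, 0 °C to rt
Reagents that add atoms: diiodomethane, ICI
Why: Hydroxyl-directed Simmons–Smith cyclopropanation (Furukawa reagent): the zinc alkoxide of 2 should deliver CH2 to the alkene face syn to the oxygen, which fixes the two cyclopropane stereocenters (later C1 and C5) relative to the carbinol.

Step 3
Reactants: 3 (1R,2S,7S)-7-methylbicyclo[5.1.0]octan-2-ol
Product: 4 (1R,7S)-7-methylbicyclo[5.1.0]octan-2-one
Conditions: Dess–Martin periodinane, NaHCO3, CH2Cl2, rt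
Reagents that add atoms: none
Why: Dess–Martin oxidation of the secondary alcohol should give the cyclopropyl ketone without touching the cyclopropane; it erases the relay carbinol and leaves C1 as the stereochemical source.

Step 4
Reactants: 4 (1R,7S)-7-methylbicyclo[5.1.0]octan-2-one; 5 3-methylbut-1-yne
Product: 8 cis-fused enone 14-nor-5βH-dauc-3-en-6-one, via ring-opened radical enolate 6 (not isolated), via vinyl radical enolate 7 (not isolated)
Conditions: SmI2 (20 mol%), Sm (20 mol%), 5 (5 equiv), THF, 55 °C, sealed tube
Reagents that add atoms: none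
Why: Radical-relay formal [3+2] cycloaddition: divalent samarium reduces the ketone of 4 to a ketyl, the exocyclic cyclopropane bond C2–C5 breaks to give primary radical/trivalent samarium enolate 6, the radical adds to the unsubstituted terminus of alkyne 5 (C2–C3 bond) to give vinyl radical 7, which attacks the enolate carbon C5 (C4–C5 bond), and the new ketyl hands its electron back to samarium, so the step is redox-neutral and catalytic. The closest known reaction type is the SmI2-catalysed coupling of alkyl cyclopropyl ketones, fused bicyclic ones included, with alkynes, in which Sm metal keeps the catalyst in the divalent state. The five-membered ring is closed by a 5-exo-trig addition of the C4 vinyl radical to C5 of the C5=C6 enolate; the seven-membered ring is already in place and the cyclopropane is spent. C5 is the only new stereocenter and is set by the tether: the C2–C3–C4 chain hangs from C1 on the face that the cyclopropane CH2 occupied and can reach C5 only from that face, so 8 should be cis-fused (H-5 β), while C4 stays sp2 for step 5. The step needs cleavage of C2–C5 and not of the ring-fusion bond C1–C5, and the fused ring is expected to secure this because the exocyclic bond overlaps with the ketyl p orbital whereas the ring-fusion bond lies close to its nodal plane; it also needs attack at the terminal alkyne carbon, which the isopropyl group and the more substituted vinyl radical favour.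

Step 5
Reactants: 8 cis-fused enone 14-nor-5βH-dauc-3-en-6-one
Product: 9 4β-hydroxy-14-nor-5βH-daucan-6-one
Conditions: Co(acac)2 (20 mol%), PhSiH3, O2 (1 atm), THF, rt
Reagents that add atoms: dioxygen, O=O
Why: Mukaiyama hydration (cobalt hydride hydrogen-atom transfer, then O2 capture): H• adds to C3 to give the tertiary C4 radical (Markovnikov), which should be captured on the convex β face of the cis-fused bicycle, anti to the C5–C6 bond, so that the OH ends up β (cis to the C1 methyl) and the isopropyl group α, while the ketone is inert.

Step 6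
Reactants: 9 4β-hydroxy-14-nor-5βH-daucan-6-one
Product: 10 4β-hydroxy-14-nor-5αH-daucan-6-one
Conditions: 1,8-diazabicyclo[5.4.0]undec-7-ene (0.5 equiv), toluene, 60 °C
Reagents that add atoms: none
Why: Base-mediated epimerisation through the C5=C6 enolate (thermodynamic control): the trans-fused epimer should be favoured because it moves C6 away from the α-isopropyl group on the concave face and allows an O–H···O=C hydrogen bond from the 4β-OH, and an amidine base should not trigger retro-aldol cleavage of the tertiary aldol.

Step 7
Reactants: 10 4β-hydroxy-14-nor-5αH-daucan-6-one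
Product: 11 4β-hydroxy-14-nor-5αH-dauc-7-en-6-one
Conditions: IBX (2 equiv), DMSO, 70 °C
Reagents that add atoms: none
Why: IBX dehydrogenation of a ketone to its enone: only the C7–C8 side can be desaturated because both carbons next to C5 (C1 and C4) are fully substituted, and the tertiary alcohol is not oxidised.

Step 8
Reactants: 11 4β-hydroxy-14-nor-5αH-dauc-7-en-6-one
Product: 12 4β-hydroxy-5αH-daucan-6-one (C8 epimers)
Conditions: Me2CuLi (3 equiv), Et2O, −78 to −40 °C; aq. NH4Cl
Reagents that add atoms: lithium dimethylcuprate, [Li+].C[Cu-]C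
Why: Conjugate addition of a Gilman cuprate to the enone puts the C14 methyl group on C8; the new C8 stereocenter needs no control because it becomes sp2 again in step 9.

Step 9
Reactants: 12 4β-hydroxy-5αH-daucan-6-one (C8 epimers)
Product: 13 4β-hydroxy-5αH-dauc-7-en-6-one
Conditions: IBX (2 equiv), DMSO, 75 °C
Reagents that add atoms: none
Why: A second IBX dehydrogenation, again confined to C7–C8, should give the β-methyl enone and remove the C8 stereocenter.

Step 10
Reactants: 13 4β-hydroxy-5αH-dauc-7-en-6-one
Product: 14 4β-hydroxy-5αH-dauca-7,9-dien-6-one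
Conditions: chloranil, t-BuOH, reflux
Reagents that add atoms: none
Why: Quinone dehydrogenation of an enone to the linear dienone (the reaction that converts 3-keto-4-ene steroids into 4,6-dienones): hydride abstraction from C10 of the extended dienol introduces C9=C10, the methyl branch offers no such path, and no stereocenter is formed.

Step 11
Reactants: 14 4β-hydroxy-5αH-dauca-7,9-dien-6-one
Product: 15 5αH-dauca-7,9-diene-4β,6α-diol
Conditions: Me4NBH(OAc)3, MeCN/AcOH (5:1), −35 °C
Reagents that add atoms: none
Why: Evans–Saksena reduction: the 4β-OH should exchange onto boron and deliver hydride intramolecularly to the β face of the C6 carbonyl (1,2-reduction), which sets the 6α-OH with an anti 1,3-diol relationship.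

Step 12
Reactants: 15 5αH-dauca-7,9-diene-4β,6α-diol
Product: 16 7α,8α-epoxy-5αH-dauc-9-ene-4β,6α-diol
Conditions: VO(acac)2 (5 mol%), t-BuOOH, CH2Cl2, 0 °C
Reagents that add atoms: tert-butyl hydroperoxide, CC(C)(C)OO
Why: Vanadium-catalysed hydroxyl-directed epoxidation of an allylic alcohol: the vanadate ester of the 6α-OH should deliver oxygen to C7=C8 on the α face (syn), setting C8, while the non-allylic C9=C10 bond stays intact.

Step 13
Reactants: 16 7α,8α-epoxy-5αH-dauc-9-ene-4β,6α-diol
Product: 17 5αH-dauc-9-ene-4β,6α,8α-triol
Conditions: NaAlH2(OCH2CH2OCH3)2, THF, 0 °C to rt; aq. NaOH work-up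
Reagents that add atoms: none
Why: Hydride opening of a 2,3-epoxy alcohol to the 1,3-diol: the aluminate bound to O6 should deliver hydride to C7, the only unhindered epoxide carbon, so the C8–O bond is kept and the 8α tertiary alcohol appears with retention.

Step 14
Reactants: 17 5αH-dauc-9-ene-4β,6α,8α-triol; 18 4-acetoxybenzoyl chloride
Product: 19 5αH-dauc-9-ene-4β,6α,8α-triol 6-(4-acetoxybenzoate)
Conditions: Et3N, 4-(dimethylamino)pyridine (10 mol%), CH2Cl2, 0 °C to rt
Reagents that add atoms: none
Why: Acylation with an acid chloride under nucleophilic catalysis: only the secondary 6α-OH should react, the C4 and C8 tertiary alcohols being too hindered, and no stereocenter changes.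

Step 15
Reactants: 19 5αH-dauc-9-ene-4β,6α,8α-triol 6-(4-acetoxybenzoate)
Product: 20 5αH-dauc-9-ene-4β,6α,8α-triol 6-(4-hydroxybenzoate) (CNP0280165.4)
Conditions: K2CO3 (0.2 equiv), MeOH, 0 °C
Reagents that add atoms: none
Why: Base-catalysed methanolysis (transesterification) of the aryl acetate, which is far more electrophilic than the hindered secondary benzoate; the phenoxide that forms deactivates that benzoate further.

## Compound list

1 | 3-methylcyclohept-2-en-1-one | CC1=CC(=O)CCCC1 | starting material
2 | (S)-3-methylcyclohept-2-en-1-ol | CC1=C[C@@H](O)CCCC1 | intermediate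
3 | (1R,2S,7S)-7-methylbicyclo[5.1.0]octan-2-ol (OH syn to the cyclopropane CH2) | C[C@]12C[C@H]1[C@@H](O)CCCC2 | intermediate
4 | (1R,7S)-7-methylbicyclo[5.1.0]octan-2-one | C[C@]12C[C@H]1C(=O)CCCC2 | intermediate
5 | 3-methylbut-1-yne | CC(C)C#C | starting material
6 | ring-opened primary radical with diiodosamarium enolate (from 4) | [CH2][C@]1(C)CCCCC(O[Sm](I)I)=C1 | intermediate
7 | vinyl radical with diiodosamarium enolate (after addition to 5) | CC(C)[C]=CC[C@]1(C)CCCCC(O[Sm](I)I)=C1 | intermediate
8 | 14-nor-5βH-dauc-3-en-6-one (cis-fused; H-5 and C1 methyl both β) | CC(C)C1=CC[C@]2(C)CCCCC(=O)[C@@H]21 | intermediate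
9 | 4β-hydroxy-14-nor-5βH-daucan-6-one (cis-fused; 4-OH cis to the C1 methyl) | CC(C)[C@]1(O)CC[C@]2(C)CCCCC(=O)[C@@H]21 | intermediate
10 | 4β-hydroxy-14-nor-5αH-daucan-6-one (trans-fused) | CC(C)[C@]1(O)CC[C@]2(C)CCCCC(=O)[C@H]21 | intermediate
11 | 4β-hydroxy-14-nor-5αH-dauc-7-en-6-one | CC(C)[C@]1(O)CC[C@]2(C)CCC=CC(=O)[C@H]21 | intermediate
12 | 4β-hydroxy-5αH-daucan-6-one (mixture of C8 epimers) | CC(C)[C@]1(O)CC[C@]2(C)CCC(C)CC(=O)[C@H]21 | intermediate
13 | 4β-hydroxy-5αH-dauc-7-en-6-one | CC(C)[C@]1(O)CC[C@]2(C)CCC(C)=CC(=O)[C@H]21 | intermediate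
14 | 4β-hydroxy-5αH-dauca-7,9-dien-6-one | CC(C)[C@]1(O)CC[C@]2(C)C=CC(C)=CC(=O)[C@H]21 | intermediate
15 | 5αH-dauca-7,9-diene-4β,6α-diol | CC(C)[C@]1(O)CC[C@]2(C)C=CC(C)=C[C@H](O)[C@H]21 | intermediate
16 | 7α,8α-epoxy-5αH-dauc-9-ene-4β,6α-diol | CC(C)[C@]1(O)CC[C@]2(C)C=C[C@]3(C)O[C@@H]3[C@H](O)[C@H]21 | intermediate
17 | 5αH-dauc-9-ene-4β,6α,8α-triol | CC(C)[C@]1(O)CC[C@]2(C)C=C[C@](C)(O)C[C@H](O)[C@H]21 | intermediate
18 | 4-acetoxybenzoyl chloride | CC(=O)Oc1ccc(cc1)C(Cl)=O | starting material
19 | 5αH-dauc-9-ene-4β,6α,8α-triol 6-(4-acetoxybenzoate) | CC(C)[C@]1(O)CC[C@]2(C)C=C[C@](C)(O)C[C@H](OC(=O)c3ccc(OC(C)=O)cc3)[C@H]21 | intermediate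
20 | 5αH-dauc-9-ene-4β,6α,8α-triol 6-(4-hydroxybenzoate) (CNP0280165.4) | CC(C)[C@]1(O)CC[C@]2(C)C=C[C@](C)(O)C[C@H](OC(=O)c3ccc(O)cc3)[C@H]21 | target

## Step count and risks

Total step count: 15. Longest linear sequence: 15 steps (1 to 20).

The three steps most likely to fail:

Step 4 (key step). What may go wrong: the ketyl opens the ring-fusion bond C1–C5 instead of C2–C5 (tertiary radical, ring-expanded products), or the primary radical is captured too slowly by the unactivated alkyne and is reduced instead. The fallback sets out from 1 and returns at 10, building the five-membered ring by polar chemistry. Copper-catalysed enantioselective conjugate addition (Cu(OTf)2, chiral N-heterocyclic carbene ligand) of the Grignard reagent BrMgCH2CH2C(OCH2CH2O)CH(CH3)2 to 1 forms the C1 quaternary centre and gives (S)-3-[2-(2-isopropyl-1,3-dioxolan-2-yl)ethyl]-3-methylcycloheptan-1-one F1. Aqueous HCl in THF removes the ketal to give (S)-3-methyl-3-(4-methyl-3-oxopentyl)cycloheptan-1-one F2. An intramolecular aldol addition under equilibrating conditions (KOt-Bu cat., t-BuOH, rt) closes C4–C5 and should funnel the aldol mixture towards the hydrogen-bonded trans-fused 10, to be separated from any C4 epimer before step 7.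

Step 5. What may go wrong: capture of the planar C4 radical by O2 on both faces (C4 epimers), or reduction of the radical to the alkane. The fallback sets out from 8 and returns at 9. Dimethyldioxirane (acetone, 0 °C) should epoxidise C3=C4 from the convex β face to give 3β,4β-epoxy-14-nor-5βH-daucan-6-one F3. LiAlH4 (THF, 0 °C) opens the epoxide at the secondary C3 and reduces the ketone, giving 14-nor-5βH-daucane-4β,6-diol F4. Dess–Martin periodinane then reoxidises the secondary C6 alcohol to give 9.

Step 10. What may go wrong: slow hydride abstraction from the neopentyl-type C10 position, competing attack at the C14 methyl group, or loss of the tertiary C4 alcohol by dehydration at reflux. The fallback sets out from 13 and returns at 14. Radical allylic bromination (N-bromosuccinimide, azobisisobutyronitrile, PhCF3, 80 °C) at the secondary γ position gives 9-bromo-4β-hydroxy-5αH-dauc-7-en-6-one F5. Dehydrobromination with LiBr and Li2CO3 in DMF (110 °C) then gives 14.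

Further compounds
F1 | step 4 | (S)-3-[2-(2-isopropyl-1,3-dioxolan-2-yl)ethyl]-3-methylcycloheptan-1-one | CC(C)C1(CC[C@]2(C)CCCCC(=O)C2)OCCO1
F2 | step 4 | (S)-3-methyl-3-(4-methyl-3-oxopentyl)cycloheptan-1-one | CC(C)C(=O)CC[C@]1(C)CCCCC(=O)C1
F3 | step 5 | 3β,4β-epoxy-14-nor-5βH-daucan-6-one | CC(C)[C@]12O[C@H]1C[C@]3(C)CCCCC(=O)[C@H]23
F4 | step 5 | 14-nor-5βH-daucane-4β,6-diol (C6 epimers) | CC(C)[C@]1(O)CC[C@]2(C)CCCCC(O)[C@@H]21
F5 | step 10 | 9-bromo-4β-hydroxy-5αH-dauc-7-en-6-one (C9 epimers) | CC(C)[C@]1(O)CC[C@]2(C)CC(Br)C(C)=CC(=O)[C@H]21
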